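A direct plan would open ω-pentadecalactone with a lithiated 2-ethyl-1,3-dithiane and, after oxidation, acetalisation and dethioacetalisation, reach the keto-acetal A1.
It would close ring B on A1 by a double Claisen condensation with diethyl oxalate and free the aldehyde A2.
It would join ring A by reductive Knoevenagel alkylation of the hydroxyquinone A3, itself made by Thiele–Winter acetoxylation of the quinone A4.
Its weakest steps would be the oxalate annulation of the diketone bis-enolate, because it has no precedent and would compete with O-acylation, self-aldol reaction and intermolecular acylation;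
the Thiele–Winter acetoxylation, because acetate could add at either free position of A4 and the wrong choice would misplace the hydroxyl group of ring A;
and the oxidation, acetalisation, dethioacetalisation and acetal hydrolysis on the chain, because these four operations would add length without adding complexity.

The route rests on building ring A and ring B de novo and together. In both rings the oxygens at C2 and C5 are para and the methyl carbon C6 is para to the chain carbon C3, so each ring divides into a squarate-derived C1–C4 unit (carbonyls, tert-butoxy, chain) and a 1-alkoxyallene C5–C6 unit (oxygen, methyl). The key step, a double thermal ring expansion of a diyne-bridged bis(4-allenyl-4-hydroxycyclobutenone), forms C1–C6 of both quinones and sets all eight ring substituents in one operation. The rings differ only in the allene used (methoxy or tert-butoxy), so the oxalate annulation, the regiochemical acetoxylation and the redox and masking steps on the chain have no counterpart.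

Key step: step 7

Remark: compounds 5, 10 and 14–18 would be racemic or mixtures of diastereomers at the cyclobutene carbinol carbons; all these centres are erased in step 7 and the target is achiral, so no configuration is specified.

Step 1
Reactants: 1 methoxyallene (1-methoxypropa-1,2-diene); 2 di-tert-butyl squarate (3,4-di-tert-butoxycyclobut-3-ene-1,2-dione)
Product: 5 2,3-di-tert-butoxy-4-[(tert-butyldimethylsilyl)oxy]-4-(1-methoxypropa-1,2-dien-1-yl)cyclobut-2-en-1-one, via 1-lithio-1-methoxyallene 3 (not isolated), via lithium alkoxide adduct 4 (not isolated)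
Conditions: 1, n-BuLi (1.05 equiv), THF, −78 → −40 °C; cannulate into 2 (1.0 equiv), THF, −78 °C; tBuMe2SiOSO2CF3 (1.1 equiv), −78 → 0 °C
Reagents that add atoms: tert-butyldimethylsilyl trifluoromethanesulfonate, CC(C)(C)[Si](C)(C)OS(=O)(=O)C(F)(F)F
Why: 1,2-addition of an α-lithiated alkoxyallene to one of the two equivalent squarate carbonyls followed by O-silylation of the tertiary alkoxide, in which inverse addition at −78 °C should stop at the mono-adduct and the new quaternary centre is racemic.

Step 2
Reactants: 6 tert-butyl propargyl ether (3-tert-butoxyprop-1-yne)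
Product: 7 tert-butoxyallene (1-tert-butoxypropa-1,2-diene)
Conditions: KOtBu (10 mol %), neat, 70 °C; distil
Reagents that add atoms: none
Why: base-catalysed propargyl-to-allenyl prototropic isomerisation, which under catalytic KOtBu should stop at the oxygen-conjugated allene because the further shift to the 1-alkynyl ether needs a stronger base.

Step 3
Reactants: 7 tert-butoxyallene; 2 di-tert-butyl squarate
Product: 10 2,3-di-tert-butoxy-4-(1-tert-butoxypropa-1,2-dien-1-yl)-4-[(tert-butyldimethylsilyl)oxy]cyclobut-2-en-1-one, via 1-tert-butoxy-1-lithioallene 8 (not isolated), via lithium alkoxide adduct 9 (not isolated)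
Conditions: 7, n-BuLi (1.05 equiv), THF, −78 → −40 °C; cannulate into 2 (1.0 equiv), THF, −78 °C; tBuMe2SiOSO2CF3 (1.1 equiv), −78 → 0 °C
Reagents that add atoms: tert-butyldimethylsilyl trifluoromethanesulfonate, CC(C)(C)[Si](C)(C)OS(=O)(=O)C(F)(F)F
Why: the same 1,2-addition of a lithiated alkoxyallene to a squarate carbonyl and O-silylation as in step 1, here with the allene whose oxygen will become the free hydroxyl group next to the methyl group of ring B.

Step 4
Reactants: 11 1,9-dibromononane
Product: 12 trideca-1,12-diyne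
Conditions: LiC≡CH·H2NCH2CH2NH2 (2.5 equiv), DMSO, 15 °C → rt
Reagents that add atoms: lithium acetylide–ethylenediamine complex, [Li]C#C.NCCN
Why: twofold SN2 alkylation of lithium acetylide by a primary dibromide in a dipolar aprotic solvent, a standard entry to terminal α,ω-diynes.

Step 5
Reactants: 12 trideca-1,12-diyne; 5 2,3-di-tert-butoxy-4-[(tert-butyldimethylsilyl)oxy]-4-(1-methoxypropa-1,2-dien-1-yl)cyclobut-2-en-1-one
Product: 14 2,3-di-tert-butoxy-4-[(tert-butyldimethylsilyl)oxy]-4-(1-methoxypropa-1,2-dien-1-yl)-1-(trideca-1,12-diyn-1-yl)cyclobut-2-en-1-ol, via lithium trideca-1,12-diyn-1-ide 13 (not isolated)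
Conditions: 12 (5 equiv), n-BuLi (1.0 equiv), THF, −78 °C; 5 (1.0 equiv), −78 → −30 °C; aq. NaHCO3; SiO2/Et3N, excess 12 recovered
Reagents that add atoms: none
Why: 1,2-addition of a lithium acetylide to the single carbonyl of 5 (the second organolithium addition of the squarate sequence), in which the excess of symmetrical 12 should keep the lithium on singly metalated chains, the bulky silyl ether should not migrate to the new alkoxide at low temperature, and the second carbinol centre forms as a diastereomer mixture that is later erased.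

Step 6
Reactants: 14 2,3-di-tert-butoxy-4-[(tert-butyldimethylsilyl)oxy]-4-(1-methoxypropa-1,2-dien-1-yl)-1-(trideca-1,12-diyn-1-yl)cyclobut-2-en-1-ol; 10 2,3-di-tert-butoxy-4-(1-tert-butoxypropa-1,2-dien-1-yl)-4-[(tert-butyldimethylsilyl)oxy]cyclobut-2-en-1-one
Product: 18 2-tert-butoxy-3-{13-[2-tert-butoxy-4-(1-tert-butoxypropa-1,2-dien-1-yl)-4-hydroxy-3-oxocyclobut-1-en-1-yl]trideca-1,12-diyn-1-yl}-4-hydroxy-4-(1-methoxypropa-1,2-dien-1-yl)cyclobut-2-en-1-one, via dilithium alkoxide acetylide 15 (not isolated), via dilithium bis-adduct dialkoxide 16 (not isolated), via bis-silyl bis-cyclobutenone 17 (not isolated)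
Conditions: n-BuLi (2.05 equiv), THF, −78 °C; 10 (1.05 equiv), −78 → −30 °C; 2,6-lutidine (4 equiv), (CF3CO)2O (2.3 equiv), −78 → 0 °C; aq. NaHCO3; then Bu4NF (2.2 equiv), AcOH (2.2 equiv), THF, 0 °C
Reagents that add atoms: none
Why: the acetylide end of 15 adds to the carbonyl of 10 as in step 5, and trifluoroacetylation of both tertiary alkoxides of 16 then triggers ionisation assisted by the ring enol ether and loss of the tert-butyl cation, a 1,3-carbonyl transposition of the Stork–Danheiser type that leaves the silylated allenyl carbinols untouched, before buffered fluoride frees the two hydroxyl groups.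

Step 7
Reactants: 18 the bis(4-allenyl-4-hydroxycyclobutenone) of step 6
Product: 21 2-tert-butoxy-3-[13-(2,5-di-tert-butoxy-4-methyl-3,6-dioxocyclohexa-1,4-dien-1-yl)trideca-1,12-diyn-1-yl]-5-methoxy-6-methylcyclohexa-2,5-diene-1,4-dione, via bis-dienylketene 19 (not isolated), via bis-o-quinone methide 20 (not isolated)
Conditions: toluene (0.005 M), 90 °C, argon
Reagents that add atoms: none
Why: Proposed new method: on heating, each 4-hydroxycyclobutenone should open by conrotatory 4π-electrocyclic cleavage of the C(=O)–C(OH) ring bond with the hydroxyl group rotating outward, which places the 1-alkoxyallenyl group cis to the new ketene (19), and the ketene carbon should then bond to the central allene carbon in a disrotatory 6π-electrocyclisation that closes ring A and ring B as six-membered rings through C1–C6. The resulting 4-hydroxy-6-methylidenecyclohexa-2,4-dienones (20) are tautomers of the quinones and should reach them by a [1,5]-hydrogen shift from O–H to the exocyclic methylene, so that the methyl group, both carbonyls and the para oxygen pattern appear without an oxidant. The closest known reaction types are the Moore rearrangement of 4-alkynyl- and 4-alkenyl-4-hydroxycyclobutenones to quinones and hydroquinones and the ring expansion of 4-allenylcyclobutenones to o-quinone methides; untested are the 1-alkoxyallenyl group on a hydroxycyclobutenone and the use at both ends of one chain. No stereocentre is formed, and the carbinol centres of 18 are erased. The step needs six-ring closure over five-ring closure to an alkylidenecyclopentenedione, which the concerted path to the sp carbon of the allene (no diradical, unlike the alkynyl case) should secure, and hydrogen shift over bimolecular capture of the o-quinone methides, which high dilution and the hydroxyl group held next to the methylene should secure. Regiochemistry is fixed before the step, because alkoxy and methyl can only arise from the allene carbons C5 and C6 while tert-butoxy and chain already sit on C2 and C3.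

Step 8
Reactants: 21 the diyne-bridged bis(quinone) of step 7
Product: 23 2-tert-butoxy-3-[13-(2,5-di-tert-butoxy-4-methyl-3,6-dioxocyclohexa-1,4-dien-1-yl)tridecyl]-5-methoxy-6-methylcyclohexa-2,5-diene-1,4-dione, via bis-hydroquinone 22 (not isolated)
Conditions: H2 (1 atm), Pd/C (10 wt %), EtOAc, rt; filter; air, EtOAc, rt
Reagents that add atoms: none
Why: heterogeneous catalytic hydrogenation, which should reduce both quinones to hydroquinones and both aryl-conjugated triple bonds to CH2CH2 without touching the tert-butyl or methyl ethers, followed by autoxidation of the electron-rich hydroquinones back to the quinones.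

Step 9
Reactants: 23 the saturated tri-tert-butyl bis(quinone) of step 8
Product: 24 2-hydroxy-3-[13-(2,5-dihydroxy-4-methyl-3,6-dioxocyclohexa-1,4-dien-1-yl)tridecyl]-5-methoxy-6-methyl-1,4-benzoquinone (CNP0107579.0)
Conditions: CF3CO2H/CH2Cl2 (1:4), 0 °C → rt
Reagents that add atoms: none
Why: acidolysis of the three tert-butyl vinylogous esters by E1 loss of 2-methylpropene under anhydrous conditions, which should leave the methyl vinylogous ester of ring A intact because no nucleophile is present to exchange it.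

**Compound list**
1 | methoxyallene (1-methoxypropa-1,2-diene) | COC=C=C | starting material
2 | di-tert-butyl squarate (3,4-di-tert-butoxycyclobut-3-ene-1,2-dione) | CC(C)(C)OC1=C(OC(C)(C)C)C(=O)C1=O | starting material
3 | 1-lithio-1-methoxyallene | [Li]C(OC)=C=C | intermediate
4 | lithium 2,3-di-tert-butoxy-1-(1-methoxypropa-1,2-dien-1-yl)-4-oxocyclobut-2-en-1-olate | [Li]OC1(C(OC)=C=C)C(OC(C)(C)C)=C(OC(C)(C)C)C1=O | intermediate
5 | 2,3-di-tert-butoxy-4-[(tert-butyldimethylsilyl)oxy]-4-(1-methoxypropa-1,2-dien-1-yl)cyclobut-2-en-1-one (racemic) | C=C=C(OC)C1(O[Si](C)(C)C(C)(C)C)C(OC(C)(C)C)=C(OC(C)(C)C)C1=O | intermediate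
6 | tert-butyl propargyl ether (3-tert-butoxyprop-1-yne) | C#CCOC(C)(C)C | starting material
7 | tert-butoxyallene (1-tert-butoxypropa-1,2-diene) | C=C=COC(C)(C)C | intermediate
8 | 1-tert-butoxy-1-lithioallene | [Li]C(OC(C)(C)C)=C=C | intermediate
9 | lithium 2,3-di-tert-butoxy-1-(1-tert-butoxypropa-1,2-dien-1-yl)-4-oxocyclobut-2-en-1-olate | [Li]OC1(C(OC(C)(C)C)=C=C)C(OC(C)(C)C)=C(OC(C)(C)C)C1=O | intermediate
10 | 2,3-di-tert-butoxy-4-(1-tert-butoxypropa-1,2-dien-1-yl)-4-[(tert-butyldimethylsilyl)oxy]cyclobut-2-en-1-one (racemic) | C=C=C(OC(C)(C)C)C1(O[Si](C)(C)C(C)(C)C)C(OC(C)(C)C)=C(OC(C)(C)C)C1=O | intermediate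
11 | 1,9-dibromononane | BrCCCCCCCCCBr | starting material
12 | trideca-1,12-diyne | C#CCCCCCCCCCC#C | intermediate
13 | lithium trideca-1,12-diyn-1-ide | [Li]C#CCCCCCCCCCC#C | intermediate
14 | 2,3-di-tert-butoxy-4-[(tert-butyldimethylsilyl)oxy]-4-(1-methoxypropa-1,2-dien-1-yl)-1-(trideca-1,12-diyn-1-yl)cyclobut-2-en-1-ol (diastereomer mixture) | C#CCCCCCCCCCC#CC1(O)C(OC(C)(C)C)=C(OC(C)(C)C)C1(O[Si](C)(C)C(C)(C)C)C(OC)=C=C | intermediate
15 | dilithium salt of 14 (lithium alkoxide at C1 of the ring and lithium acetylide at the chain end) | [Li]C#CCCCCCCCCCC#CC1(O[Li])C(OC(C)(C)C)=C(OC(C)(C)C)C1(O[Si](C)(C)C(C)(C)C)C(OC)=C=C | intermediate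
16 | dilithium bis-adduct: trideca-1,12-diyne-1,13-diyl chain joining C1 of two 2,3-di-tert-butoxy-4-[(tert-butyldimethylsilyl)oxy]cyclobut-2-en-1-olates, C4 carrying 1-methoxyallenyl at one end and 1-tert-butoxyallenyl at the other | C=C=C(OC)C1(O[Si](C)(C)C(C)(C)C)C(OC(C)(C)C)=C(OC(C)(C)C)C1(O[Li])C#CCCCCCCCCCC#CC2(O[Li])C(OC(C)(C)C)=C(OC(C)(C)C)C2(O[Si](C)(C)C(C)(C)C)C(OC(C)(C)C)=C=C | intermediate
17 | bis-silyl bis(cyclobutenone): compound 18 with both 4-hydroxyl groups as tert-butyldimethylsilyl ethers | C=C=C(OC)C1(O[Si](C)(C)C(C)(C)C)C(=O)C(OC(C)(C)C)=C1C#CCCCCCCCCCC#CC2=C(OC(C)(C)C)C(=O)C2(O[Si](C)(C)C(C)(C)C)C(OC(C)(C)C)=C=C | intermediate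
18 | 2-tert-butoxy-3-{13-[2-tert-butoxy-4-(1-tert-butoxypropa-1,2-dien-1-yl)-4-hydroxy-3-oxocyclobut-1-en-1-yl]trideca-1,12-diyn-1-yl}-4-hydroxy-4-(1-methoxypropa-1,2-dien-1-yl)cyclobut-2-en-1-one (diastereomer mixture) | C=C=C(OC)C1(O)C(=O)C(OC(C)(C)C)=C1C#CCCCCCCCCCC#CC2=C(OC(C)(C)C)C(=O)C2(O)C(OC(C)(C)C)=C=C | intermediate
19 | bis(dienylketene): at each end the chain alkyne carbon is bonded to a carbon that carries C(OtBu)=C=O and is doubly bonded to C(OH)(1-alkoxyallenyl), the allenyl group cis to the ketene (methoxy at one end, tert-butoxy at the other) | C=C=C(OC)/C(O)=C(/C#CCCCCCCCCCC#C/C(=C(O)/C(OC(C)(C)C)=C=C)C(OC(C)(C)C)=C=O)C(OC(C)(C)C)=C=O | intermediate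
20 | bis(o-quinone methide): 2-tert-butoxy-3-{13-[2,5-di-tert-butoxy-6-hydroxy-4-methylidene-3-oxocyclohexa-1,5-dien-1-yl]trideca-1,12-diyn-1-yl}-4-hydroxy-5-methoxy-6-methylidenecyclohexa-2,4-dien-1-one | C=C1C(=O)C(OC(C)(C)C)=C(C#CCCCCCCCCCC#CC2=C(OC(C)(C)C)C(=O)C(=C)C(OC(C)(C)C)=C2O)C(O)=C1OC | intermediate
21 | 2-tert-butoxy-3-[13-(2,5-di-tert-butoxy-4-methyl-3,6-dioxocyclohexa-1,4-dien-1-yl)trideca-1,12-diyn-1-yl]-5-methoxy-6-methylcyclohexa-2,5-diene-1,4-dione | COC1=C(C)C(=O)C(OC(C)(C)C)=C(C#CCCCCCCCCCC#CC2=C(OC(C)(C)C)C(=O)C(C)=C(OC(C)(C)C)C2=O)C1=O | intermediate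
22 | 2-tert-butoxy-3-[13-(2,5-di-tert-butoxy-3,6-dihydroxy-4-methylphenyl)tridecyl]-5-methoxy-6-methylbenzene-1,4-diol | COc1c(C)c(O)c(OC(C)(C)C)c(CCCCCCCCCCCCCc2c(OC(C)(C)C)c(O)c(C)c(OC(C)(C)C)c2O)c1O | intermediate
23 | 2-tert-butoxy-3-[13-(2,5-di-tert-butoxy-4-methyl-3,6-dioxocyclohexa-1,4-dien-1-yl)tridecyl]-5-methoxy-6-methylcyclohexa-2,5-diene-1,4-dione | COC1=C(C)C(=O)C(OC(C)(C)C)=C(CCCCCCCCCCCCCC2=C(OC(C)(C)C)C(=O)C(C)=C(OC(C)(C)C)C2=O)C1=O | intermediate
24 | 2-hydroxy-3-[13-(2,5-dihydroxy-4-methyl-3,6-dioxocyclohexa-1,4-dien-1-yl)tridecyl]-5-methoxy-6-methyl-1,4-benzoquinone (CNP0107579.0) | COC1=C(C)C(=O)C(O)=C(CCCCCCCCCCCCCC2=C(O)C(=O)C(C)=C(O)C2=O)C1=O | target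

**Step count and risks**

Total steps: 9. Longest linear sequence: 6 steps (steps 2, 3, 6, 7, 8, 9; the branches through steps 1 and 5 or 4 and 5 are equally long).

Steps most likely to fail:

Step 7 (key step, proposed new method). The o-quinone methide ends may be captured by dimerisation or hetero-Diels–Alder reaction before the hydrogen shift, or five-ring closure may compete. The fallback sets out from 2 and 12 and comes back at 21. The allenyl groups would be replaced by 1-alkoxyprop-1-enyl groups, whose thermal ring expansion to hydroquinones is established chemistry. α-Lithiated 1-methoxyprop-1-ene (t-BuLi, THF) would add to 2 and silylation would give the 1-methoxyprop-1-enyl silyl ether F1; α-lithiated 1-tert-butoxyprop-1-ene would give the tert-butoxy analogue F2. The operations of steps 5 and 6 would then lead through the mono-adduct alcohol F3 to the bis(4-hydroxy-4-propenylcyclobutenone) F4. Heating in toluene would give the diyne-bridged bis(hydroquinone) F5, and Ag2O in CH2Cl2 would oxidise it to 21.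

Step 6. The trifluoroacetic anhydride may acylate or hydrolyse the allenyl ethers, the silyl group may migrate to the neighbouring alkoxide so that the wrong carbinol ionises, or the second acetylide addition may be slow. The fallback sets out from 2 and 12 and comes back at 21. The chain would be placed on the squarate before the two-carbon units, so that no acid is used once these are present. Dilithiated 12 and two equivalents of 2, then (CF3CO)2O, would give the bis(4-tert-butoxycyclobutenedione) F6. (Z)-2-Lithio-1-methoxyprop-1-ene (one equivalent) and then (Z)-1-tert-butoxy-2-lithioprop-1-ene, both from the bromides and t-BuLi, would add at the ketone carbonyl next to the tert-butoxy carbon and give the mixed bis(4-hydroxycyclobutenone) F7, which must be separated from the two symmetrical adducts. Thermolysis would give the diyne-bridged bis(hydroquinone) F8, and Ag2O would oxidise it to 21.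

Step 8. A hydroquinone hydroxyl group may cyclise onto the neighbouring triple bond to a benzofuran faster than the triple bond is hydrogenated. The fallback sets out from 21 and comes back at 23. Reductive acetylation (Zn, Ac2O, NaOAc) would give the diyne tetraacetate F9, hydrogenation over Pd/C in EtOAc would give the saturated tetraacetate F10, and K2CO3 in MeOH under air would remove the acetates and reoxidise the hydroquinones to 23.

Further compounds
F1 | step 7 | 2,3-di-tert-butoxy-4-[(tert-butyldimethylsilyl)oxy]-4-(1-methoxyprop-1-en-1-yl)cyclobut-2-en-1-one (E/Z mixture) | CC=C(OC)C1(O[Si](C)(C)C(C)(C)C)C(OC(C)(C)C)=C(OC(C)(C)C)C1=O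
F2 | step 7 | 2,3-di-tert-butoxy-4-(1-tert-butoxyprop-1-en-1-yl)-4-[(tert-butyldimethylsilyl)oxy]cyclobut-2-en-1-one (E/Z mixture) | CC=C(OC(C)(C)C)C1(O[Si](C)(C)C(C)(C)C)C(OC(C)(C)C)=C(OC(C)(C)C)C1=O
F3 | step 7 | 2,3-di-tert-butoxy-4-[(tert-butyldimethylsilyl)oxy]-4-(1-methoxyprop-1-en-1-yl)-1-(trideca-1,12-diyn-1-yl)cyclobut-2-en-1-ol | C#CCCCCCCCCCC#CC1(O)C(OC(C)(C)C)=C(OC(C)(C)C)C1(O[Si](C)(C)C(C)(C)C)C(OC)=CC
F4 | step 7 | 2-tert-butoxy-3-{13-[2-tert-butoxy-4-(1-tert-butoxyprop-1-en-1-yl)-4-hydroxy-3-oxocyclobut-1-en-1-yl]trideca-1,12-diyn-1-yl}-4-hydroxy-4-(1-methoxyprop-1-en-1-yl)cyclobut-2-en-1-one | CC=C(OC)C1(O)C(=O)C(OC(C)(C)C)=C1C#CCCCCCCCCCC#CC2=C(OC(C)(C)C)C(=O)C2(O)C(OC(C)(C)C)=CC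
F5 | step 7 | 2-tert-butoxy-3-[13-(2,5-di-tert-butoxy-3,6-dihydroxy-4-methylphenyl)trideca-1,12-diyn-1-yl]-5-methoxy-6-methylbenzene-1,4-diol | COc1c(C)c(O)c(OC(C)(C)C)c(C#CCCCCCCCCCC#Cc2c(OC(C)(C)C)c(O)c(C)c(OC(C)(C)C)c2O)c1O
F6 | step 6 | 3,3'-(trideca-1,12-diyne-1,13-diyl)bis(4-tert-butoxycyclobut-3-ene-1,2-dione) | O=C1C(=O)C(OC(C)(C)C)=C1C#CCCCCCCCCCC#CC2=C(OC(C)(C)C)C(=O)C2=O
F7 | step 6 | trideca-1,12-diyne-1,13-diyl chain joining C2 of two 3-tert-butoxy-4-hydroxycyclobut-2-en-1-ones, C4 carrying 1-methoxyprop-1-en-2-yl at one end and 1-tert-butoxyprop-1-en-2-yl at the other | COC=C(C)C1(O)C(=O)C(C#CCCCCCCCCCC#CC2=C(OC(C)(C)C)C(O)(C(C)=COC(C)(C)C)C2=O)=C1OC(C)(C)C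
F8 | step 6 | 2-tert-butoxy-3-[13-(2,5-di-tert-butoxy-3,6-dihydroxy-4-methylphenyl)trideca-1,12-diyn-1-yl]-5-methoxy-6-methylbenzene-1,4-diol | COc1c(C)c(O)c(OC(C)(C)C)c(C#CCCCCCCCCCC#Cc2c(OC(C)(C)C)c(O)c(C)c(OC(C)(C)C)c2O)c1O
F9 | step 8 | 2-tert-butoxy-3-[13-(3,6-diacetoxy-2,5-di-tert-butoxy-4-methylphenyl)trideca-1,12-diyn-1-yl]-5-methoxy-6-methyl-1,4-phenylene diacetate | COc1c(C)c(OC(C)=O)c(OC(C)(C)C)c(C#CCCCCCCCCCC#Cc2c(OC(C)(C)C)c(OC(C)=O)c(C)c(OC(C)(C)C)c2OC(C)=O)c1OC(C)=O
F10 | step 8 | 2-tert-butoxy-3-[13-(3,6-diacetoxy-2,5-di-tert-butoxy-4-methylphenyl)tridecyl]-5-methoxy-6-methyl-1,4-phenylene diacetate | COc1c(C)c(OC(C)=O)c(OC(C)(C)C)c(CCCCCCCCCCCCCc2c(OC(C)(C)C)c(OC(C)=O)c(C)c(OC(C)(C)C)c2OC(C)=O)c1OC(C)=O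
A1 | direct plan | 17-(1,3-dioxolan-2-yl)heptadecane-3,4-dione | CCC(=O)C(=O)CCCCCCCCCCCCCC1OCCO1
A2 | direct plan | 13-(2,5-dihydroxy-4-methyl-3,6-dioxocyclohexa-1,4-dien-1-yl)tridecanal | CC1=C(O)C(=O)C(CCCCCCCCCCCCC=O)=C(O)C1=O
A3 | direct plan | 5-hydroxy-2-methoxy-3-methylcyclohexa-2,5-diene-1,4-dione | COC1=C(C)C(=O)C(O)=CC1=O
A4 | direct plan | 2-methoxy-3-methylcyclohexa-2,5-diene-1,4-dione | COC1=C(C)C(=O)C=CC1=O
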